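**Retrosynthetic overview**
1. The strategy rests on C3' of the hexanoic acid chain on ring carbon C6. Its two arms both begin with CH2 (C2'H2–CO2H and C4'H2–C5'H2–C6'H3), so it is stored as the non-stereogenic C3 of a 3-arylcyclobutanone. A catalyst-controlled Baeyer–Villiger oxygen insertion turns that ring into the (R)-β-aryl-γ-butyrolactone (C=O arm = C2'/C1', CH2–O arm = C4').
2. The lactone is opened to the bromo ester and a Cu-catalysed ethyl coupling completes the propyl arm. The C8 prenyl group comes last, by O-prenylation of C5–OH and a para-Claisen–Cope shift, followed by saponification.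
3. The cyclobutanone comes from the C6 styrene (dichloroketene [2+2], Zn), and the styrene from the chroman phenol (phenol-directed ortho-formylation at C6, benzylation, Wittig).
4. The chroman comes from Mitsunobu closure of O1–C2 with inversion. The open chain is made by Negishi union (C4–C4a) of an Evans syn-aldol-derived alkylzinc with the bis-MOM ether of 2-iodo-5-methoxyresorcinol.
5. Ring order: benzene ring (bought), dihydropyran ring of the chroman (step 9), cyclobutanone (step 13), γ-lactone (step 14, opened again in step 15).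

Key step: step 14

Assumption: the (R)-configured phosphoric acid is taken to give the (R)-lactone, as it does with simpler 3-arylcyclobutanones; if a trial run shows the opposite sense on this aryl group, the (S)-acid is used.

**Step 1**
Reactants: 1 (S)-4-benzyl-3-propionyloxazolidin-2-one; 2 acetaldehyde
Product: 4 (S)-4-benzyl-3-[(2S,3R)-3-hydroxy-2-methylbutanoyl]oxazolidin-2-one, via dibutylboron Z-enolate 3 (not isolated)
Conditions: Bu2BOTf, i-Pr2NEt, CH2Cl2, 0 °C; 2, −78 → 0 °C; pH 7 buffer, MeOH, 30% H2O2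
Reagents that add atoms: none
Why: Evans syn aldol, in which the Z-boron enolate reacts through a Zimmerman–Traxler chair on the face away from the auxiliary benzyl group, which should set C2 (S) and C3 (R) of the butanoyl chain (the future chroman C3 and, before inversion, C2).

**Step 2**
Reactants: 4 (S)-4-benzyl-3-[(2S,3R)-3-hydroxy-2-methylbutanoyl]oxazolidin-2-one
Product: 5 (S)-4-benzyl-3-[(2S,3R)-3-(tert-butyldimethylsilyloxy)-2-methylbutanoyl]oxazolidin-2-one
Conditions: TBSOTf, 2,6-lutidine, CH2Cl2, 0 °C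
Reagents that add atoms: tert-butyldimethylsilyl trifluoromethanesulfonate, CC(C)(C)[Si](C)(C)OS(=O)(=O)C(F)(F)F
Why: Silyl ether formation masks the carbinol for the organometallic steps and touches no stereocentre.

**Step 3**
Reactants: 5 (S)-4-benzyl-3-[(2S,3R)-3-(tert-butyldimethylsilyloxy)-2-methylbutanoyl]oxazolidin-2-one
Product: 6 (2R,3R)-3-(tert-butyldimethylsilyloxy)-2-methylbutan-1-ol
Conditions: LiBH4, MeOH (1 equiv), THF, 0 °C; 1 M NaOH
Reagents that add atoms: none
Why: Reductive cleavage of the N-acyl oxazolidinone by borohydride gives the primary alcohol and the free auxiliary without enolisation of the α-centre (the descriptor changes only because of ranking).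

**Step 4**
Reactants: 6 (2R,3R)-3-(tert-butyldimethylsilyloxy)-2-methylbutan-1-ol
Product: 7 tert-butyl{[(2R,3S)-4-iodo-3-methylbutan-2-yl]oxy}dimethylsilane
Conditions: I2, PPh3, imidazole, CH2Cl2, 0 °C → rt
Reagents that add atoms: iodine, II
Why: Appel-type iodination proceeds by SN2 displacement of the alkoxyphosphonium at the primary carbon, so both stereocentres stay as they are.

**Step 5**
Reactants: 8 5-methoxyresorcinol
Product: 9 1-methoxy-3,5-bis(methoxymethoxy)benzene
Conditions: MOMCl, i-Pr2NEt, CH2Cl2, 0 °C → rt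
Reagents that add atoms: chloromethyl methyl ether, COCCl
Why: Williamson-type O-alkylation of both phenols installs two acetal groups that later direct the metalation.

**Step 6**
Reactants: 9 1-methoxy-3,5-bis(methoxymethoxy)benzene
Product: 11 2-iodo-5-methoxy-1,3-bis(methoxymethoxy)benzene, via aryllithium 10 (not isolated)
Conditions: n-BuLi, THF, 0 °C → rt; I2, −78 °C
Reagents that add atoms: iodine, II
Why: Directed ortho-metalation should occur at the carbon flanked by the two chelating OMOM groups (stronger directors than OMe), and iodine traps the aryllithium there.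

**Step 7**
Reactants: 7 tert-butyl{[(2R,3S)-4-iodo-3-methylbutan-2-yl]oxy}dimethylsilane; 11 2-iodo-5-methoxy-1,3-bis(methoxymethoxy)benzene
Product: 13 tert-butyl({(2R,3R)-4-[4-methoxy-2,6-bis(methoxymethoxy)phenyl]-3-methylbutan-2-yl}oxy)dimethylsilane, via alkylzinc iodide 12 (not isolated)
Conditions: 7, Zn dust, LiCl, THF, 40 °C; then 11, Pd(OAc)2 (2 mol%), 2-dicyclohexylphosphino-2',6'-dimethoxybiphenyl (SPhos, 4 mol%), THF, 50 °C
Reagents that add atoms: none
Why: Negishi cross-coupling, in which zinc inserts into the primary C–I bond and the bulky biarylphosphine–palladium catalyst joins the primary alkylzinc to the hindered aryl iodide without touching the two sp3 stereocentres.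

**Step 8**
Reactants: 13 tert-butyl({(2R,3R)-4-[4-methoxy-2,6-bis(methoxymethoxy)phenyl]-3-methylbutan-2-yl}oxy)dimethylsilane
Product: 14 2-[(2R,3R)-3-hydroxy-2-methylbutyl]-5-methoxybenzene-1,3-diol
Conditions: conc. HCl (cat.), MeOH, 45 °C
Reagents that add atoms: none
Why: Acid-catalysed methanolysis removes both MOM acetals and the silyl ether in one operation, and methanol captures the formaldehyde equivalents as dimethoxymethane.

**Step 9**
Reactants: 14 2-[(2R,3R)-3-hydroxy-2-methylbutyl]-5-methoxybenzene-1,3-diol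
Product: 15 (2S,3R)-7-methoxy-2,3-dimethylchroman-5-ol
Conditions: PPh3, DIAD, THF, 0 °C → rt
Reagents that add atoms: none
Why: Intramolecular Mitsunobu etherification, in which either of the two equivalent phenol oxygens displaces the activated secondary carbinol by 6-exo-tet SN2 with inversion (R → S), should give the trans-2,3-dimethylchroman.

**Step 10**
Reactants: 15 (2S,3R)-7-methoxy-2,3-dimethylchroman-5-ol
Product: 16 (2S,3R)-5-hydroxy-7-methoxy-2,3-dimethylchroman-6-carbaldehyde
Conditions: MgCl2, Et3N, (CH2O)n, MeCN, 80 °C; aq. HCl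
Reagents that add atoms: paraformaldehyde (as formaldehyde), C=O
Why: Magnesium-mediated ortho-formylation of phenols (Casnati–Skattebøl) delivers formaldehyde only ortho to the magnesium phenoxide, so C6, the one free ortho position, should be formylated and C8 (para) left alone.

**Step 11**
Reactants: 16 (2S,3R)-5-hydroxy-7-methoxy-2,3-dimethylchroman-6-carbaldehyde
Product: 17 (2S,3R)-5-(benzyloxy)-7-methoxy-2,3-dimethylchroman-6-carbaldehyde
Conditions: BnBr, K2CO3, DMF, 50 °C
Reagents that add atoms: benzyl bromide, BrCc1ccccc1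
Why: Williamson ether synthesis on the phenoxide protects C5–OH with a group that survives the ketene, zinc, peroxide and Grignard steps and is removed later by hydrogenolysis.

**Step 12**
Reactants: 17 (2S,3R)-5-(benzyloxy)-7-methoxy-2,3-dimethylchroman-6-carbaldehyde
Product: 18 (2S,3R)-5-(benzyloxy)-6-ethenyl-7-methoxy-2,3-dimethylchroman
Conditions: Ph3PCH3Br, KOt-Bu, THF, 0 °C → rt
Reagents that add atoms: methyltriphenylphosphonium bromide, C[P+](c1ccccc1)(c1ccccc1)c1ccccc1.[Br-]
Why: Wittig methylenation with the small unstabilised ylide should convert even this doubly ortho-substituted aldehyde into the styrene.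

**Step 13**
Reactants: 18 (2S,3R)-5-(benzyloxy)-6-ethenyl-7-methoxy-2,3-dimethylchroman; 19 trichloroacetyl chloride
Product: 21 3-[(2S,3R)-5-(benzyloxy)-7-methoxy-2,3-dimethylchroman-6-yl]cyclobutan-1-one, via 2,2-dichlorocyclobutanone 20 (not isolated)
Conditions: 19, Zn(Cu) couple, POCl3, Et2O, rt (slow addition); filter, concentrate; then Zn dust, AcOH, rt → 50 °C
Reagents that add atoms: none
Why: Ketene–alkene [2+2] cycloaddition of dichloroketene made in the flask (carbonyl carbon to the terminal CH2, CCl2 to the benzylic carbon) followed by reductive dechlorination with zinc gives the 3-arylcyclobutanone, and the two C3 epimers of 20 converge because C3 of 21 is not stereogenic.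

**Step 14**
Reactants: 21 3-[(2S,3R)-5-(benzyloxy)-7-methoxy-2,3-dimethylchroman-6-yl]cyclobutan-1-one
Product: 23 (R)-4-[(2S,3R)-5-(benzyloxy)-7-methoxy-2,3-dimethylchroman-6-yl]dihydrofuran-2(3H)-one, via peroxy hemiketal 22 (not isolated)
Conditions: 30% aq. H2O2 (1.5 equiv), (R)-3,3'-di(pyren-1-yl)-5,5',6,6',7,7',8,8'-octahydro-1,1'-binaphthalene-2,2'-diyl hydrogen phosphate (10 mol%), CHCl3, −40 °C
Reagents that add atoms: hydrogen peroxide, OO
Why: H2O2 and the ketone are held together by the bifunctional phosphoric acid (P–OH to C=O, P=O to HOO), the peroxide adds to the strained carbonyl to give the Criegee-type peroxy hemiketal 22, and the ring CH2 lying antiperiplanar to the O–O bond migrates to oxygen with retention while water leaves. The closest known reaction is the chiral-phosphoric-acid-catalysed Baeyer–Villiger desymmetrisation of 3-arylcyclobutanones with aqueous H2O2. The γ-lactone is formed by ring expansion from four to five members through a 1,2-shift of carbon to oxygen, not by a cyclisation. The new stereocentre (lactone C4, later C3' of the acid) is under catalyst control, because the chiral pocket decides which of the two ring CH2 groups (made non-equivalent only by the remote chroman centres) takes the migrating position, and the (R)-lactone is the one required. The step needs chemoselectivity for the ketone over the trialkoxybenzene ring and the benzyl ether, which the ring strain of the cyclobutanone secures by letting H2O2 without any peracid react at −40 °C.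

**Step 15**
Reactants: 23 (R)-4-[(2S,3R)-5-(benzyloxy)-7-methoxy-2,3-dimethylchroman-6-yl]dihydrofuran-2(3H)-one
Product: 24 ethyl (R)-3-[(2S,3R)-5-(benzyloxy)-7-methoxy-2,3-dimethylchroman-6-yl]-4-bromobutanoate
Conditions: Me3SiBr, EtOH, CH2Cl2, 0 °C → rt
Reagents that add atoms: bromotrimethylsilane, C[Si](C)(C)Br; ethanol, CCO
Why: Lactone ring opening by bromide at the activated alkyl C–O bond (SN2 at CH2) with esterification of the acyl end by ethanol keeps the two arms different and does not involve the stereocentre.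

**Step 16**
Reactants: 24 ethyl (R)-3-[(2S,3R)-5-(benzyloxy)-7-methoxy-2,3-dimethylchroman-6-yl]-4-bromobutanoate
Product: 25 ethyl (R)-3-[(2S,3R)-5-(benzyloxy)-7-methoxy-2,3-dimethylchroman-6-yl]hexanoate
Conditions: EtMgBr (slow addition), Li2CuCl4 (5 mol%), NMP, THF, −20 → 0 °C
Reagents that add atoms: ethylmagnesium bromide, CC[Mg]Br
Why: Copper-catalysed Kochi-type sp3–sp3 coupling of a Grignard reagent with a primary bromide, which with NMP at low temperature is expected to be faster than attack on the ester, turns CH2Br into the propyl arm.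

**Step 17**
Reactants: 25 ethyl (R)-3-[(2S,3R)-5-(benzyloxy)-7-methoxy-2,3-dimethylchroman-6-yl]hexanoate
Product: 26 ethyl (R)-3-[(2S,3R)-5-hydroxy-7-methoxy-2,3-dimethylchroman-6-yl]hexanoate
Conditions: H2 (1 atm), Pd/C, EtOAc–EtOH, rt
Reagents that add atoms: none
Why: Hydrogenolysis of the benzyl aryl ether frees C5–OH at a stage with no alkene present, and neutral ethanol keeps the hydroxy ester in its open form.

**Step 18**
Reactants: 26 ethyl (R)-3-[(2S,3R)-5-hydroxy-7-methoxy-2,3-dimethylchroman-6-yl]hexanoate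
Product: 27 ethyl (R)-3-[(2S,3R)-7-methoxy-2,3-dimethyl-5-(3-methylbut-2-en-1-yloxy)chroman-6-yl]hexanoate
Conditions: prenyl bromide, K2CO3, DMF, rt
Reagents that add atoms: 1-bromo-3-methylbut-2-ene, CC(C)=CCBr
Why: Williamson O-alkylation of the phenoxide at the primary allylic carbon is favoured in DMF, and under base the phenoxide–ethyl ester form is preferred over the dihydrocoumarin.

**Step 19**
Reactants: 27 ethyl (R)-3-[(2S,3R)-7-methoxy-2,3-dimethyl-5-(3-methylbut-2-en-1-yloxy)chroman-6-yl]hexanoate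
Product: 30 ethyl (R)-3-[(2S,3R)-5-hydroxy-7-methoxy-2,3-dimethyl-8-(3-methylbut-2-en-1-yl)chroman-6-yl]hexanoate, via ortho-dienone 28 (not isolated), via para-dienone 29 (not isolated)
Conditions: PhNEt2, 190 °C, sealed tube, Ar
Reagents that add atoms: none
Why: Para-Claisen rearrangement, in which the aromatic Claisen shift to a blocked ortho carbon (C6 shown; the C4a dienone would converge) is followed by a Cope shift to C8 and enolisation, places the normal prenyl group at the only free ring position; any dihydrocoumarin formed by loss of ethanol gives the same acid in step 20.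

**Step 20**
Reactants: 30 ethyl (R)-3-[(2S,3R)-5-hydroxy-7-methoxy-2,3-dimethyl-8-(3-methylbut-2-en-1-yl)chroman-6-yl]hexanoate
Product: 31 (R)-3-[(2S,3R)-5-hydroxy-7-methoxy-2,3-dimethyl-8-(3-methylbut-2-en-1-yl)chroman-6-yl]hexanoic acid
Conditions: LiOH, THF–MeOH–H2O, rt; 1 M HCl to pH 4, 0 °C
Reagents that add atoms: lithium hydroxide (aqueous), [Li+].[OH-]
Why: Ester saponification (acyl–oxygen cleavage) followed by cold, mild acidification should release the hydroxy acid in its open form without touching the prenyl group or the three stereocentres.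

**Compound list**
1 | (S)-4-benzyl-3-propionyloxazolidin-2-one | CCC(=O)N1[C@@H](Cc2ccccc2)COC1=O | starting material
2 | acetaldehyde | CC=O | starting material
3 | (S)-4-benzyl-3-[(Z)-1-(dibutylboranyloxy)prop-1-en-1-yl]oxazolidin-2-one | CCCCB(CCCC)O/C(=C\C)N1[C@@H](Cc2ccccc2)COC1=O | intermediate (not isolated)
4 | (S)-4-benzyl-3-[(2S,3R)-3-hydroxy-2-methylbutanoyl]oxazolidin-2-one | C[C@@H](O)[C@H](C)C(=O)N1[C@@H](Cc2ccccc2)COC1=O | intermediate
5 | (S)-4-benzyl-3-[(2S,3R)-3-(tert-butyldimethylsilyloxy)-2-methylbutanoyl]oxazolidin-2-one | C[C@@H](O[Si](C)(C)C(C)(C)C)[C@H](C)C(=O)N1[C@@H](Cc2ccccc2)COC1=O | intermediate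
6 | (2R,3R)-3-(tert-butyldimethylsilyloxy)-2-methylbutan-1-ol | C[C@@H](O[Si](C)(C)C(C)(C)C)[C@H](C)CO | intermediate
7 | tert-butyl{[(2R,3S)-4-iodo-3-methylbutan-2-yl]oxy}dimethylsilane | C[C@@H](O[Si](C)(C)C(C)(C)C)[C@H](C)CI | intermediate
8 | 5-methoxyresorcinol | COc1cc(O)cc(O)c1 | starting material
9 | 1-methoxy-3,5-bis(methoxymethoxy)benzene | COCOc1cc(OC)cc(OCOC)c1 | intermediate
10 | [4-methoxy-2,6-bis(methoxymethoxy)phenyl]lithium | [Li]c1c(OCOC)cc(OC)cc1OCOC | intermediate (not isolated)
11 | 2-iodo-5-methoxy-1,3-bis(methoxymethoxy)benzene | Ic1c(OCOC)cc(OC)cc1OCOC | intermediate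
12 | [(2S,3R)-3-(tert-butyldimethylsilyloxy)-2-methylbutyl]zinc iodide | C[C@@H](O[Si](C)(C)C(C)(C)C)[C@H](C)C[Zn]I | intermediate (not isolated)
13 | tert-butyl({(2R,3R)-4-[4-methoxy-2,6-bis(methoxymethoxy)phenyl]-3-methylbutan-2-yl}oxy)dimethylsilane | C[C@@H](O[Si](C)(C)C(C)(C)C)[C@H](C)Cc1c(OCOC)cc(OC)cc1OCOC | intermediate
14 | 2-[(2R,3R)-3-hydroxy-2-methylbutyl]-5-methoxybenzene-1,3-diol | C[C@@H](O)[C@H](C)Cc1c(O)cc(OC)cc1O | intermediate
15 | (2S,3R)-7-methoxy-2,3-dimethylchroman-5-ol | COc1cc(O)c2c(c1)O[C@@H](C)[C@H](C)C2 | intermediate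
16 | (2S,3R)-5-hydroxy-7-methoxy-2,3-dimethylchroman-6-carbaldehyde | O=Cc1c(O)c2c(cc1OC)O[C@@H](C)[C@H](C)C2 | intermediate
17 | (2S,3R)-5-(benzyloxy)-7-methoxy-2,3-dimethylchroman-6-carbaldehyde | O=Cc1c(OCc3ccccc3)c2c(cc1OC)O[C@@H](C)[C@H](C)C2 | intermediate
18 | (2S,3R)-5-(benzyloxy)-6-ethenyl-7-methoxy-2,3-dimethylchroman | C=Cc1c(OCc3ccccc3)c2c(cc1OC)O[C@@H](C)[C@H](C)C2 | intermediate
19 | trichloroacetyl chloride | O=C(Cl)C(Cl)(Cl)Cl | starting material
20 | 3-[(2S,3R)-5-(benzyloxy)-7-methoxy-2,3-dimethylchroman-6-yl]-2,2-dichlorocyclobutan-1-one (both C3 epimers) | O=C1CC(C1(Cl)Cl)c1c(OCc3ccccc3)c2c(cc1OC)O[C@@H](C)[C@H](C)C2 | intermediate (not isolated)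
21 | 3-[(2S,3R)-5-(benzyloxy)-7-methoxy-2,3-dimethylchroman-6-yl]cyclobutan-1-one | O=C1CC(C1)c1c(OCc3ccccc3)c2c(cc1OC)O[C@@H](C)[C@H](C)C2 | intermediate
22 | 3-[(2S,3R)-5-(benzyloxy)-7-methoxy-2,3-dimethylchroman-6-yl]-1-hydroperoxycyclobutan-1-ol | OOC1(O)CC(C1)c1c(OCc3ccccc3)c2c(cc1OC)O[C@@H](C)[C@H](C)C2 | intermediate (not isolated)
23 | (R)-4-[(2S,3R)-5-(benzyloxy)-7-methoxy-2,3-dimethylchroman-6-yl]dihydrofuran-2(3H)-one | O=C1C[C@@H](CO1)c1c(OCc3ccccc3)c2c(cc1OC)O[C@@H](C)[C@H](C)C2 | intermediate
24 | ethyl (R)-3-[(2S,3R)-5-(benzyloxy)-7-methoxy-2,3-dimethylchroman-6-yl]-4-bromobutanoate | CCOC(=O)C[C@@H](CBr)c1c(OCc3ccccc3)c2c(cc1OC)O[C@@H](C)[C@H](C)C2 | intermediate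
25 | ethyl (R)-3-[(2S,3R)-5-(benzyloxy)-7-methoxy-2,3-dimethylchroman-6-yl]hexanoate | CCC[C@H](CC(=O)OCC)c1c(OCc3ccccc3)c2c(cc1OC)O[C@@H](C)[C@H](C)C2 | intermediate
26 | ethyl (R)-3-[(2S,3R)-5-hydroxy-7-methoxy-2,3-dimethylchroman-6-yl]hexanoate | CCC[C@H](CC(=O)OCC)c1c(O)c2c(cc1OC)O[C@@H](C)[C@H](C)C2 | intermediate
27 | ethyl (R)-3-[(2S,3R)-7-methoxy-2,3-dimethyl-5-(3-methylbut-2-en-1-yloxy)chroman-6-yl]hexanoate | CCC[C@H](CC(=O)OCC)c1c(OCC=C(C)C)c2c(cc1OC)O[C@@H](C)[C@H](C)C2 | intermediate
28 | ethyl 3-[(2S,3R)-7-methoxy-2,3-dimethyl-6-(2-methylbut-3-en-2-yl)-5-oxo-3,4,5,6-tetrahydro-2H-chromen-6-yl]hexanoate (chain centre as in 27; C6 unassigned) | CCC[C@H](CC(=O)OCC)C1(C(C)(C)C=C)C(=O)C2=C(C=C1OC)O[C@@H](C)[C@H](C)C2 | intermediate (not isolated)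
29 | ethyl 3-[(2S,3R)-7-methoxy-2,3-dimethyl-8-(3-methylbut-2-en-1-yl)-5-oxo-3,4,5,8-tetrahydro-2H-chromen-6-yl]hexanoate (chain centre as in 27; C8 unassigned) | CCC[C@H](CC(=O)OCC)C1=C(OC)C(CC=C(C)C)C(O[C@@H](C)[C@H](C)C2)=C2C1=O | intermediate (not isolated)
30 | ethyl (R)-3-[(2S,3R)-5-hydroxy-7-methoxy-2,3-dimethyl-8-(3-methylbut-2-en-1-yl)chroman-6-yl]hexanoate | CCC[C@H](CC(=O)OCC)c1c(O)c2c(c(CC=C(C)C)c1OC)O[C@@H](C)[C@H](C)C2 | intermediate
31 | (R)-3-[(2S,3R)-5-hydroxy-7-methoxy-2,3-dimethyl-8-(3-methylbut-2-en-1-yl)chroman-6-yl]hexanoic acid | CCC[C@H](CC(=O)O)c1c(O)c2c(c(CC=C(C)C)c1OC)O[C@@H](C)[C@H](C)C2 | target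

**Step count**
Total steps: 20. Longest linear sequence: 18 steps (steps 1–4, then 7–20, from imide 1); the arene branch (steps 5 and 6) joins at step 7.

**Steps most likely to fail**

Step 14 (key step). The catalyst may discriminate poorly between the two ring CH2 groups when the aryl group carries two ortho substituents, giving low selectivity at the new centre. Slow peroxide addition at −40 °C would also leave time for oxidation of the electron-rich ring. The fallback sets out from aldehyde 17 and comes back at ester 25, so that steps 12 to 16 are no longer needed. A Masamune–Roush Horner–Wadsworth–Emmons reaction of 17 with (R)-3-[2-(diethoxyphosphoryl)acetyl]-4-phenyloxazolidin-2-one (LiCl, i-Pr2NEt, MeCN) should give (R)-3-{(E)-3-[(2S,3R)-5-(benzyloxy)-7-methoxy-2,3-dimethylchroman-6-yl]acryloyl}-4-phenyloxazolidin-2-one F1. Auxiliary-controlled conjugate addition of the propylcopper reagent from n-PrMgBr and CuBr·SMe2 (THF–Me2S, −40 °C), on the face of the magnesium-chelated s-cis imide away from the phenyl group, is expected to give (R)-3-{(R)-3-[(2S,3R)-5-(benzyloxy)-7-methoxy-2,3-dimethylchroman-6-yl]hexanoyl}-4-phenyloxazolidin-2-one F2. Ethanolysis with bromomagnesium ethoxide (EtMgBr, EtOH, THF, 0 °C) then releases ester 25.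

Step 16. Deprotonation next to the ester by the Grignard reagent, followed by 3-exo-tet closure to a cyclopropane, or addition to the ester carbonyl, may outrun the copper-catalysed substitution at the β-branched bromide. The fallback reverses the polarity; it sets out from bromo ester 24 and comes back at phenol 26. Zinc insertion (Zn dust, LiCl, THF, 50 °C) should give [(R)-2-[(2S,3R)-5-(benzyloxy)-7-methoxy-2,3-dimethylchroman-6-yl]-4-ethoxy-4-oxobutyl]zinc bromide F3, a non-basic reagent that tolerates the ester. Negishi coupling with vinyl bromide (Pd(OAc)2, 2-dicyclohexylphosphino-2',6'-dimethoxybiphenyl, THF, rt) gives ethyl (R)-3-[(2S,3R)-5-(benzyloxy)-7-methoxy-2,3-dimethylchroman-6-yl]hex-5-enoate F4. Hydrogenation under the conditions of step 17 saturates the alkene and cleaves the benzyl ether in the same operation, giving 26.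

Step 19. Fragmentation of the prenyl ether (loss of isoprene and return to the phenol) may compete with the two consecutive sigmatropic shifts at 190 °C. The fallback replaces the rearrangement by a cross-coupling; it sets out from phenol 26 and comes back at 30. Iodination with N-iodosuccinimide (MeCN, 0 °C) can only occur at C8, the single free ring position, and should give ethyl (R)-3-[(2S,3R)-5-hydroxy-8-iodo-7-methoxy-2,3-dimethylchroman-6-yl]hexanoate F5. Linear-selective Negishi coupling with prenylzinc bromide in excess (Pd(OAc)2, 2-dicyclohexylphosphino-2',6'-bis(dimethylamino)biphenyl, THF, rt) then gives 30.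

**Further compounds**
F1 | step 14 | (R)-3-{(E)-3-[(2S,3R)-5-(benzyloxy)-7-methoxy-2,3-dimethylchroman-6-yl]acryloyl}-4-phenyloxazolidin-2-one | O=C(/C=C/c1c(OCc3ccccc3)c2c(cc1OC)O[C@@H](C)[C@H](C)C2)N1[C@H](c2ccccc2)COC1=O
F2 | step 14 | (R)-3-{(R)-3-[(2S,3R)-5-(benzyloxy)-7-methoxy-2,3-dimethylchroman-6-yl]hexanoyl}-4-phenyloxazolidin-2-one | CCC[C@H](CC(=O)N1[C@H](c2ccccc2)COC1=O)c1c(OCc3ccccc3)c2c(cc1OC)O[C@@H](C)[C@H](C)C2
F3 | step 16 | [(R)-2-[(2S,3R)-5-(benzyloxy)-7-methoxy-2,3-dimethylchroman-6-yl]-4-ethoxy-4-oxobutyl]zinc bromide | CCOC(=O)C[C@@H](C[Zn]Br)c1c(OCc3ccccc3)c2c(cc1OC)O[C@@H](C)[C@H](C)C2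
F4 | step 16 | ethyl (R)-3-[(2S,3R)-5-(benzyloxy)-7-methoxy-2,3-dimethylchroman-6-yl]hex-5-enoate | C=CC[C@H](CC(=O)OCC)c1c(OCc3ccccc3)c2c(cc1OC)O[C@@H](C)[C@H](C)C2
F5 | step 19 | ethyl (R)-3-[(2S,3R)-5-hydroxy-8-iodo-7-methoxy-2,3-dimethylchroman-6-yl]hexanoate | CCC[C@H](CC(=O)OCC)c1c(O)c2c(c(I)c1OC)O[C@@H](C)[C@H](C)C2
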